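Nothing in these flasks makes right-handed substrate, so an excess of it cannot arise except by loss of left-handed substrate. The readings show the right-handed substrate staying near its charge. We therefore read the excess at the end from how much left-handed substrate has gone, and we must decide whether to wait for south-east or stop at west.

| setting | spring | noon | dawn | south-east | west |
|---|---|---|---|---|---|
| left-handed substrate | 28 mM | 44 mM | 20 mM | 20 mM | 20 mM |
| right-handed substrate | 28 mM | 44 mM | 20 mM | 20 mM | 20 mM |
| coupling partner | 40 mM | 40 mM | 20 mM | 40.0 mM | 40.0 mM |
| precatalyst | 20 µM | 20 µM | 20 µM | 20 µM | 20 µM |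
| added ligand | 20 µM | 20 µM | 20 µM | 20 µM | 20 µM |
| remark | run made earlier | run made earlier | run made earlier |  |  |
| time |  |  |  | 20 min | 10 min |

| run | time / min | right-handed substrate / % | left-handed substrate / % | left-handed product / % |
|---|---|---|---|---|
| spring | 1.50 | 48.6 | 49.7 | 0 |
| spring | 3.00 | 49.9 | 48.5 | 3.1 |
| spring | 6.00 | 49.3 | 46.7 | 3.1 |
| spring | 10.0 | 49.3 | 44.2 | 5.0 |
| spring | 20.0 | 49.5 | 38.8 | 8.9 |
| noon | 2.00 | 50.6 | 50.4 | 0 |
| noon | 5.00 | 51.2 | 47.8 | 2.0 |
| noon | 10.0 | 48.9 | 46.5 | 2.6 |
| noon | 15.0 | 48.6 | 43.4 | 7.2 |
| noon | 20.0 | 49.1 | 40.7 | 8.1 |
| dawn | 2.00 | 50.2 | 49.1 | 0.1 |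
| dawn | 5.00 | 50.7 | 47.4 | 0.6 |
| dawn | 10.0 | 51.0 | 46.3 | 5.2 |
| dawn | 15.0 | 50.3 | 43.2 | 5.2 |
| dawn | 20.0 | 51.5 | 43.9 | 8.3 |

(scatter of a reading: 1 percentage point)

- free catalyst is single-handed; left-handed substrate and right-handed substrate are mirror images of each other, charged as a racemate, each of them at the stated concentration
- an excess is the difference of the two amounts in percent of their sum
- an excess is below zero if the other one leads

- the flask that ends with the higher excess of right-handed substrate over left-handed substrate among what is left of the two, or "neither" when 2 percentage points or less lies between them (south-east / west / neither)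
- excess of right-handed substrate over left-handed substrate among what is left of the two at the end, south-east
- excess of right-handed substrate over left-handed substrate among what is left of the two at the end, west

The two flasks are charged alike, so the choice turns on time, but the size of the gain needs a rate. Dawn has the same substrate charge. Its last readings give left-handed substrate 43.9% and left-handed product 8.3%, two measures of one loss, and together they put the left-handed substrate at 42.8%. That is a loss exponent, ln(charge/rest), of 0.155.

We commit to a pseudo-first-order loss whose exponent grows with the dose c(coupling partner)·t. The exponent per unit dose is the dose constant 0.00648 M⁻¹ s⁻¹. Spring, with twice dawn's partner, shows 0.224, more than dawn's. But it holds more substrate, and noon's 0.191 is lower than spring's, so the first power is a commitment, not a proof.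

West then has dawn's dose. With the right-handed substrate at its charge, we expect 7.76% for west and 15.4% for south-east. The wait buys 7.6 percentage points, more than the margin of 2 points, so we wait.

The forecast gives south-east, with 10.7% and 5.4%, both below ours: “The longer flask clearly leads”.

The flask gives south-east, with 15.0% against 7.35%.

    free catalyst + left-handed substrate ⇌ catalyst intermediate A (K = 60.0 M⁻¹, k = 590 M⁻¹ s⁻¹)
    free catalyst + right-handed substrate ⇌ catalyst intermediate B (K = 62.0 M⁻¹, k = 470 M⁻¹ s⁻¹)
    coupling partner + catalyst intermediate A → free catalyst + left-handed product (k = 31.0 M⁻¹ s⁻¹)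
    coupling partner + catalyst intermediate B → free catalyst + right-handed product (k = 0.480 M⁻¹ s⁻¹)
    free catalyst + added ligand ⇌ idle complex, settled at all times (K = 1.10 × 10⁵ M⁻¹)
    coupling partner + precatalyst → free catalyst + spent reagent (k = 0.590 M⁻¹ s⁻¹)

West trails south-east because of its shorter time: it ends at 7.35%, and without the difference in time at 15.0%. The dawn run without scatter ends at 7.38%. Raising its partner to 40.0 mM gives 15.0%, cutting its time to 10 min gives 3.49%, and both together, which is west, give 7.35%, so equal dose returned nearly equal excess.

Now take west with 160 mM of coupling partner. The dose constant gives left-handed substrate 26.8% and excess 30.2%. The computed flask gives 29.4% and 25.4%.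

The numbers in the tables stem from a simulated flask for substances that don't exist; the scatter is artificial.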